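**Retrosynthetic overview**
1. The target is (2S)-naringenin joined to apigenin through C3'–C3''' of the two rings B; the last step frees all six phenols from benzyl ethers by neutral hydrogenolysis.
2. Key disconnection, flavanone ring C at C3–C4 and O1–C2: ring A becomes 2,4-bis(benzyloxy)-6-hydroxybenzaldehyde and C2/C3 become a terminal arylacetylene on ring B. One flask joins them by rhodium hydroacylation (C3–C4) and a catalytic asymmetric oxa-Michael closure (O1–C2, sets C2); the closure copies the chalcone isomerase step of flavonoid biosynthesis.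
3. Enabling feature: in the flavanone, O1 and the carbonyl carbon C4 are ortho substituents of ring A (a salicyloyl unit) and C2 lies β to C4 through C3. Ring C is therefore a β-aryloxy ketone, the formal [4+2] adduct of O1–C8a–C4a–C4 with C2≡C3.
4. The alkyne comes from a biaryl aldehyde (Seyferth–Gilbert homologation). The biaryl bond comes from Suzuki–Miyaura coupling of a 3'-bromoflavone with an arylboronate, both rings B deriving from 4-(benzyloxy)-3-bromobenzaldehyde. The flavone comes from a chalcone (Claisen–Schmidt condensation, oxidative cyclisation).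
5. Order of ring formation: flavone ring C (step 2), biaryl bond (step 4), flavanone ring C with its stereocentre (step 7).

Key step: step 7

The thiourea pseudoenantiomer that gives the (2S) sense at C2 is used in step 7; the first run shows which one this is, and the conditions are the same for both.

**Route**

Step 1
Reactants: 1 1-[2,4-bis(benzyloxy)-6-hydroxyphenyl]ethan-1-one; 2 4-(benzyloxy)-3-bromobenzaldehyde
Product: 3 (E)-1-[2,4-bis(benzyloxy)-6-hydroxyphenyl]-3-[4-(benzyloxy)-3-bromophenyl]prop-2-en-1-one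
Conditions: KOH (50 % aq.), EtOH, rt
Reagents that add atoms: none
Why: Claisen–Schmidt condensation, in which the methyl ketone enolate of 1 adds to the non-enolisable aldehyde 2 and the aldol dehydrates to the (E)-enone, while the chelated 2'-hydroxyl, the benzyl ethers and the aryl bromide are inert to ethanolic KOH.

Step 2
Reactants: 3 (E)-1-[2,4-bis(benzyloxy)-6-hydroxyphenyl]-3-[4-(benzyloxy)-3-bromophenyl]prop-2-en-1-one
Product: 4 5,7-bis(benzyloxy)-2-[4-(benzyloxy)-3-bromophenyl]-4H-chromen-4-one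
Conditions: I2 (10 mol %), DMSO, 120 °C
Reagents that add atoms: none
Why: Iodine-catalysed oxidative cyclisation of a 2'-hydroxychalcone (oxa-Michael closure, α-iodination, loss of HI, reoxidation of iodide by DMSO) should give the flavone ring C without touching the aryl bromide.

Step 3
Reactants: 2 4-(benzyloxy)-3-bromobenzaldehyde
Product: 5 4-(benzyloxy)-3-(4,4,5,5-tetramethyl-1,3,2-dioxaborolan-2-yl)benzaldehyde
Conditions: PdCl2(dppf) (3 mol %), KOAc, 1,4-dioxane, 90 °C
Reagents that add atoms: bis(pinacolato)diboron, CC1(C)OB(OC1(C)C)B1OC(C)(C)C(C)(C)O1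
Why: Miyaura borylation of an aryl bromide with zerovalent palladium and the weak base KOAc tolerates the aldehyde and the benzyl ether.

Step 4
Reactants: 4 5,7-bis(benzyloxy)-2-[4-(benzyloxy)-3-bromophenyl]-4H-chromen-4-one; 5 4-(benzyloxy)-3-(4,4,5,5-tetramethyl-1,3,2-dioxaborolan-2-yl)benzaldehyde
Product: 6 4-(benzyloxy)-3-{2-(benzyloxy)-5-[5,7-bis(benzyloxy)-4-oxo-4H-chromen-2-yl]phenyl}benzaldehyde
Conditions: Pd(OAc)2 (5 mol %), SPhos, K3PO4, toluene/H2O, 90 °C
Reagents that add atoms: none
Why: Suzuki–Miyaura coupling with a bulky biarylphosphine should form the 2,2'-dialkoxybiaryl bond, and the phosphate base leaves the chromone and the aldehyde intact.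

Step 5
Reactants: 6 4-(benzyloxy)-3-{2-(benzyloxy)-5-[5,7-bis(benzyloxy)-4-oxo-4H-chromen-2-yl]phenyl}benzaldehyde
Product: 7 5,7-bis(benzyloxy)-2-{4-(benzyloxy)-3-[2-(benzyloxy)-5-ethynylphenyl]phenyl}-4H-chromen-4-one
Conditions: K2CO3, MeOH/THF, 0 °C to rt
Reagents that add atoms: dimethyl (1-diazo-2-oxopropyl)phosphonate, COP(=O)(OC)C(=[N+]=[N-])C(C)=O
Why: Seyferth–Gilbert homologation with the Ohira–Bestmann reagent converts the aryl aldehyde into the terminal alkyne under carbonate/methanol conditions mild enough for the chromone.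

Step 6
Reactants: 8 2,4,6-trihydroxybenzaldehyde
Product: 9 2,4-bis(benzyloxy)-6-hydroxybenzaldehyde
Conditions: K2CO3 (2 equiv), DMF, rt
Reagents that add atoms: benzyl bromide, BrCc1ccccc1
Why: Williamson etherification takes the para hydroxyl and one of the two equivalent ortho hydroxyls, and the remaining ortho hydroxyl is deactivated by its hydrogen bond to the formyl group.

Step 7
Reactants: 7 5,7-bis(benzyloxy)-2-{4-(benzyloxy)-3-[2-(benzyloxy)-5-ethynylphenyl]phenyl}-4H-chromen-4-one; 9 2,4-bis(benzyloxy)-6-hydroxybenzaldehyde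
Product: 11 (2S)-5,7-bis(benzyloxy)-2-(4-(benzyloxy)-3-{2-(benzyloxy)-5-[5,7-bis(benzyloxy)-4-oxo-4H-chromen-2-yl]phenyl}phenyl)-2,3-dihydro-4H-chromen-4-one, via 2'-hydroxychalcone 10 (not isolated)
Conditions: [Rh(cod)Cl]2 (2.5 mol %), dppf (5 mol %), Na2CO3 (5 mol %), toluene, 80 °C; then 0 °C, quinidine- or quinine-derived 3,5-bis(trifluoromethyl)phenyl thiourea (20 mol %, pseudoenantiomer chosen for 2S), 0 °C to rt
Reagents that add atoms: none
Why: The monovalent rhodium phenoxide of 9 inserts into the formyl C–H bond to give a chelated trivalent acyl rhodium hydride, the alkyne of 7 inserts into Rh–H with rhodium at the unsubstituted carbon, and C–C reductive elimination forms C3–C4 and releases (E)-2'-hydroxychalcone 10; the cinchona thiourea then binds the enone carbonyl by hydrogen bonds while its quinuclidine nitrogen activates the phenol, which adds to C2 and forms O1–C2. The closest known reaction types are the rhodium-catalysed salicylaldehyde–alkyne hydroacylation with in-flask oxa-Michael closure to chroman-4-ones and the cinchona-thiourea-catalysed cyclisation of 2'-hydroxychalcones, the laboratory form of the chalcone isomerase step. Ring C of the flavanone is closed by a 6-endo-trig oxa-Michael addition of O1 to the enone terminus C2. The only new stereocentre, C2, is set by the catalyst, which shields one face of the bound enone so that O1 attacks the other face to give (2S). The step needs linear regioselectivity in the alkyne insertion, secured by the unsubstituted alkyne terminus and the wide-bite-angle diphosphine, and it needs reaction at one aldehyde and one enone only, secured by the ortho hydroxyl of 9 (chelation, no decarbonylation) and by the flavone enone of 7 carrying no free ortho phenol. Little racemic background is expected in the first stage because the hydrogen-bonded 6'-benzyloxy-2'-hydroxychalcone does not cyclise without a soluble base.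

Step 8
Reactants: 11 (2S)-5,7-bis(benzyloxy)-2-(4-(benzyloxy)-3-{2-(benzyloxy)-5-[5,7-bis(benzyloxy)-4-oxo-4H-chromen-2-yl]phenyl}phenyl)-2,3-dihydro-4H-chromen-4-one
Product: 12 (2S)-2-{3-[5-(5,7-dihydroxy-4-oxo-4H-chromen-2-yl)-2-hydroxyphenyl]-4-hydroxyphenyl}-5,7-dihydroxy-2,3-dihydro-4H-chromen-4-one
Conditions: H2 (1 atm), Pd/C (10 %), THF/MeOH, rt
Reagents that add atoms: none
Why: Hydrogenolysis of the six benzyl aryl ethers runs under neutral conditions, so the base-labile C2 stereocentre is not opened to the chalcone, and the chromone double bond and the aryl ketones should survive one atmosphere of hydrogen at room temperature.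

**Compound list**
1 | 1-[2,4-bis(benzyloxy)-6-hydroxyphenyl]ethan-1-one | CC(=O)c1c(O)cc(OCc2ccccc2)cc1OCc1ccccc1 | starting material
2 | 4-(benzyloxy)-3-bromobenzaldehyde | O=Cc1ccc(OCc2ccccc2)c(Br)c1 | starting material
3 | (E)-1-[2,4-bis(benzyloxy)-6-hydroxyphenyl]-3-[4-(benzyloxy)-3-bromophenyl]prop-2-en-1-one | O=C(/C=C/c1ccc(OCc2ccccc2)c(Br)c1)c1c(O)cc(OCc2ccccc2)cc1OCc1ccccc1 | intermediate
4 | 5,7-bis(benzyloxy)-2-[4-(benzyloxy)-3-bromophenyl]-4H-chromen-4-one | O=c1cc(-c2ccc(OCc3ccccc3)c(Br)c2)oc2cc(OCc3ccccc3)cc(OCc3ccccc3)c12 | intermediate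
5 | 4-(benzyloxy)-3-(4,4,5,5-tetramethyl-1,3,2-dioxaborolan-2-yl)benzaldehyde | O=Cc1ccc(OCc2ccccc2)c(B2OC(C)(C)C(C)(C)O2)c1 | intermediate
6 | 4-(benzyloxy)-3-{2-(benzyloxy)-5-[5,7-bis(benzyloxy)-4-oxo-4H-chromen-2-yl]phenyl}benzaldehyde | O=Cc1ccc(OCc2ccccc2)c(-c2cc(-c3cc(=O)c4c(OCc5ccccc5)cc(OCc5ccccc5)cc4o3)ccc2OCc2ccccc2)c1 | intermediate
7 | 5,7-bis(benzyloxy)-2-{4-(benzyloxy)-3-[2-(benzyloxy)-5-ethynylphenyl]phenyl}-4H-chromen-4-one | C#Cc1ccc(OCc2ccccc2)c(-c2cc(-c3cc(=O)c4c(OCc5ccccc5)cc(OCc5ccccc5)cc4o3)ccc2OCc2ccccc2)c1 | intermediate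
8 | 2,4,6-trihydroxybenzaldehyde | O=Cc1c(O)cc(O)cc1O | starting material
9 | 2,4-bis(benzyloxy)-6-hydroxybenzaldehyde | O=Cc1c(O)cc(OCc2ccccc2)cc1OCc1ccccc1 | intermediate
10 | (E)-1-[2,4-bis(benzyloxy)-6-hydroxyphenyl]-3-(4-(benzyloxy)-3-{2-(benzyloxy)-5-[5,7-bis(benzyloxy)-4-oxo-4H-chromen-2-yl]phenyl}phenyl)prop-2-en-1-one (2'-hydroxychalcone, formed in the flask) | O=C(/C=C/c1ccc(OCc2ccccc2)c(-c2cc(-c3cc(=O)c4c(OCc5ccccc5)cc(OCc5ccccc5)cc4o3)ccc2OCc2ccccc2)c1)c1c(O)cc(OCc2ccccc2)cc1OCc1ccccc1 | intermediate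
11 | (2S)-5,7-bis(benzyloxy)-2-(4-(benzyloxy)-3-{2-(benzyloxy)-5-[5,7-bis(benzyloxy)-4-oxo-4H-chromen-2-yl]phenyl}phenyl)-2,3-dihydro-4H-chromen-4-one | O=C1C[C@@H](c2ccc(OCc3ccccc3)c(-c3cc(-c4cc(=O)c5c(OCc6ccccc6)cc(OCc6ccccc6)cc5o4)ccc3OCc3ccccc3)c2)Oc2cc(OCc3ccccc3)cc(OCc3ccccc3)c21 | intermediate
12 | (2S)-2-{3-[5-(5,7-dihydroxy-4-oxo-4H-chromen-2-yl)-2-hydroxyphenyl]-4-hydroxyphenyl}-5,7-dihydroxy-2,3-dihydro-4H-chromen-4-one | O=C1C[C@@H](c2ccc(O)c(-c3cc(-c4cc(=O)c5c(O)cc(O)cc5o4)ccc3O)c2)Oc2cc(O)cc(O)c21 | target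

**Step count and risks**

Total steps: 8. Longest linear sequence: 6 steps (steps 1, 2, 4, 5, 7, 8; 1 → 3 → 4 → 6 → 7 → 11 → 12).

Steps most likely to fail:

Step 7. The alkyne may insert with the opposite regiochemistry and give the branched enone, which cannot close to a flavanone. The facial selectivity of the oxa-Michael closure on an enone without a second activating group may be poor, and slow reversible ring opening may erode the enantiomeric purity. The fallback sets out from aldehyde 6 and ketone 1 and comes back at 11, using the ester-activated version of the same asymmetric closure. Ketone 1 is C-carboxylated through its dianion (LiN(SiMe3)2, di-tert-butyl dicarbonate, THF, −78 °C) to tert-butyl 3-[2,4-bis(benzyloxy)-6-hydroxyphenyl]-3-oxopropanoate F1. Knoevenagel condensation with 6 (piperidine, AcOH, toluene, 4 Å sieves) gives the alkylidene β-keto ester tert-butyl 2-[2,4-bis(benzyloxy)-6-hydroxybenzoyl]-3-(4-(benzyloxy)-3-{2-(benzyloxy)-5-[5,7-bis(benzyloxy)-4-oxo-4H-chromen-2-yl]phenyl}phenyl)prop-2-enoate F2. The quinidine- or quinine-derived thiourea (selected for the drawn configuration; toluene, −25 °C) closes ring C on this doubly activated acceptor, which offers two-point binding, to give tert-butyl (2S,3R)-5,7-bis(benzyloxy)-2-(4-(benzyloxy)-3-{2-(benzyloxy)-5-[5,7-bis(benzyloxy)-4-oxo-4H-chromen-2-yl]phenyl}phenyl)-4-oxochromane-3-carboxylate F3. Warming with TsOH in toluene at 80 °C removes the ester by loss of isobutene and decarboxylation and gives 11.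

Step 8. Hydrogen may also reduce the chromone C2=C3 bond or the flavanone ketone, or cleave the benzylic C2–O1 bond, and the last benzyl ethers may come off slowly on a product that binds to the catalyst. The fallback sets out from 11 and comes back at 12 with a non-reductive Lewis-acid ether cleavage: BCl3 and pentamethylbenzene in CH2Cl2 at −78 °C, where the arene traps each benzyl cation. This fallback makes no new compound (F0).

Step 2. Hydrogen iodide formed at high temperature may remove the benzyl group next to the carbonyl, or iodinate the electron-rich ring A. The fallback sets out from ketone 1 and comes back at 4 by a Baker–Venkataraman sequence that replaces steps 1 and 2. The phenol of 1 is esterified with commercial 4-(benzyloxy)-3-bromobenzoic acid (EDC, DMAP, CH2Cl2) to 2-acetyl-3,5-bis(benzyloxy)phenyl 4-(benzyloxy)-3-bromobenzoate F4. KOH in pyridine at 50 °C moves the aroyl group from oxygen to the methyl carbon and gives 1-[2,4-bis(benzyloxy)-6-hydroxyphenyl]-3-[4-(benzyloxy)-3-bromophenyl]propane-1,3-dione F5. Cyclodehydration (TsOH cat., toluene, reflux) gives 4.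

Further compounds
F1 | step 7 | tert-butyl 3-[2,4-bis(benzyloxy)-6-hydroxyphenyl]-3-oxopropanoate | CC(C)(C)OC(=O)CC(=O)c1c(O)cc(OCc2ccccc2)cc1OCc1ccccc1
F2 | step 7 | tert-butyl 2-[2,4-bis(benzyloxy)-6-hydroxybenzoyl]-3-(4-(benzyloxy)-3-{2-(benzyloxy)-5-[5,7-bis(benzyloxy)-4-oxo-4H-chromen-2-yl]phenyl}phenyl)prop-2-enoate (alkene isomers not separated) | CC(C)(C)OC(=O)C(=Cc1ccc(OCc2ccccc2)c(-c2cc(-c3cc(=O)c4c(OCc5ccccc5)cc(OCc5ccccc5)cc4o3)ccc2OCc2ccccc2)c1)C(=O)c1c(O)cc(OCc2ccccc2)cc1OCc1ccccc1
F3 | step 7 | tert-butyl (2S,3R)-5,7-bis(benzyloxy)-2-(4-(benzyloxy)-3-{2-(benzyloxy)-5-[5,7-bis(benzyloxy)-4-oxo-4H-chromen-2-yl]phenyl}phenyl)-4-oxochromane-3-carboxylate | O=C1[C@H](C(=O)OC(C)(C)C)[C@@H](c2ccc(OCc3ccccc3)c(-c3cc(-c4cc(=O)c5c(OCc6ccccc6)cc(OCc6ccccc6)cc5o4)ccc3OCc3ccccc3)c2)Oc2cc(OCc3ccccc3)cc(OCc3ccccc3)c21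
F0 | step 8 | none | none
F4 | step 2 | 2-acetyl-3,5-bis(benzyloxy)phenyl 4-(benzyloxy)-3-bromobenzoate | CC(=O)c1c(OC(=O)c2ccc(OCc3ccccc3)c(Br)c2)cc(OCc2ccccc2)cc1OCc1ccccc1
F5 | step 2 | 1-[2,4-bis(benzyloxy)-6-hydroxyphenyl]-3-[4-(benzyloxy)-3-bromophenyl]propane-1,3-dione | O=C(CC(=O)c1ccc(OCc2ccccc2)c(Br)c1)c1c(O)cc(OCc2ccccc2)cc1OCc1ccccc1
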